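**Retrosynthetic overview**
1. Target 19 ⇐ racemate 18 by enantiomer-selective Kornblum–DeLaMare resolution; 18 ⇐ peroxyhemiketal 17 by acid-catalysed exchange with MeOH (C6 under anomeric control).
2. 17 ⇐ cyclobutenol 15 by cobalt-mediated aerobic ring expansion (O2 inserted into a C–C bond of the four-membered ring); this is the only event that builds the 1,2-dioxene.
3. 15 ⇐ cyclobutenone 13 + hexadecyl Grignard reagent (from chloride 6).
4. 13 ⇐ cyclobutanone + methyl bromoacetate, then dehydrogenation; 6 ⇐ 1-bromohexane + 2 × 1-bromo-5-chloropentane.
5. Ring order: the four-membered carbocycle is bought, desaturated, and then expanded to the six-membered endoperoxide, the single ring of the target.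

Assumption: the sense of enantiomer discrimination by 9-O-acetylcupreidine in step 8 is assigned by analogy; if it is opposite, the pseudo-enantiomer 9-O-acetylcupreine (C21H24N2O3) is used instead.

Note on stereochemistry: both stereocentres of 15 are destroyed in step 6 (C4 becomes the ketone carbon, C1 a planar radical), so the diastereomer ratio of 15 does not matter. C3 of the dioxene is therefore racemic until step 8, which selects the (3S,6S) enantiomer (maximum 50%). C6 is set in step 7. Racemic 15 is drawn as one enantiomer to show its relative configuration. Racemic 18 is written as its two enantiomers because step 8 gives them different fates.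

**Step 1**
Reactants: 1 1-bromohexane; 2 1-bromo-5-chloropentane
Product: 4 1-chloroundecane, via hexylmagnesium bromide 3 (not isolated)
Conditions: Mg, THF, rt; then Br(CH2)5Cl, Li2CuCl4 (2 mol %), THF, 0 °C
Reagents that add atoms: none
Why: Copper-catalysed Kochi-type cross-coupling of a primary Grignard reagent with a primary alkyl bromide is selective for C–Br over C–Cl, so the chloride survives as the handle for the next Grignard formation and no stereocentre is formed.

**Step 2**
Reactants: 4 1-chloroundecane; 2 1-bromo-5-chloropentane
Product: 6 1-chlorohexadecane, via undecylmagnesium chloride 5 (not isolated)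
Conditions: Mg, THF, reflux; then Br(CH2)5Cl, Li2CuCl4 (2 mol %), THF, 0 °C
Reagents that add atoms: none
Why: The same bromide-selective Kochi coupling adds the last five carbons and leaves a terminal chloride for step 5, with no stereocentre involved.

**Step 3**
Reactants: 7 cyclobutanone; 8 methyl bromoacetate
Product: 11 methyl 2-(2-oxocyclobutyl)acetate (racemic), via 1-(cyclobut-1-en-1-yl)pyrrolidine 9 (not isolated), via 1-[2-(2-methoxy-2-oxoethyl)cyclobutylidene]pyrrolidinium bromide 10 (not isolated)
Conditions: pyrrolidine, benzene, reflux (Dean–Stark); then BrCH2CO2Me, MeCN, 60 °C; then H2O, rt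
Reagents that add atoms: water, O
Why: Stork enamine alkylation gives C-alkylation with the reactive α-bromo ester and avoids the self-aldol reaction of the cyclobutanone lithium enolate; the new stereocentre is racemic and is erased in step 6.

**Step 4**
Reactants: 11 methyl 2-(2-oxocyclobutyl)acetate
Product: 13 methyl 2-(4-oxocyclobut-2-en-1-yl)acetate (racemic), via methyl 2-[2-(trimethylsilyloxy)cyclobut-2-en-1-yl]acetate 12 (not isolated)
Conditions: LiN(i-Pr)2, Me3SiCl, THF, −78 °C; then Pd(OAc)2 (10 mol %), O2 (1 atm), DMSO, rt
Reagents that add atoms: none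
Why: Kinetic deprotonation takes the unsubstituted α′-CH2, and Saegusa–Ito oxidation of the silyl enol ether (oxa-π-allyl complex of divalent palladium, β-hydride elimination, reoxidation of zerovalent palladium by O2) places the double bond away from the substituted carbon, whose racemic stereocentre is untouched.

**Step 5**
Reactants: 6 1-chlorohexadecane; 13 methyl 2-(4-oxocyclobut-2-en-1-yl)acetate
Product: 15 methyl 2-[(1S*,4R*)-4-hexadecyl-4-hydroxycyclobut-2-en-1-yl]acetate (racemic, OH cis to CH2CO2Me), via hexadecylmagnesium chloride 14 (not isolated)
Conditions: Mg, THF, reflux; CeCl3, THF, −78 °C; then 13, −78 °C; AcOH, −78 °C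
Reagents that add atoms: none
Why: Imamoto-type CeCl3-promoted Grignard addition gives clean 1,2-addition to the strained enone from the face anti to the side chain (ketone far faster than the methyl ester at −78 °C), and the cold acidic quench avoids oxy-anion-accelerated ring opening and lactonisation of the alkoxide onto the cis ester.

**Step 6**
Reactants: 15 methyl 2-[(1S*,4R*)-4-hexadecyl-4-hydroxycyclobut-2-en-1-yl]acetate
Product: 17 methyl 2-(6-hexadecyl-6-hydroxy-3,6-dihydro-1,2-dioxin-3-yl)acetate (racemic at C3, C6 anomers interconvert), via methyl (4Z)-3-hydroperoxy-6-oxodocos-4-enoate 16 (not isolated)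
Conditions: Co(acac)2 (10 mol %), O2 (1 atm), CH2Cl2, 0 °C → rt, dark
Reagents that add atoms: dioxygen, O=O
Why: Proposed new method: aerobic O–O insertion into a cyclobut-2-en-1-ol, in which the trivalent cobalt alkoxide formed from Co(acac)2 and O2 undergoes strain-driven β-scission of the ring bond from the carbinol carbon C4 to the sp3 carbon C1 (scission toward the sp2 carbon would give a vinyl radical) to a Z-configured 1-acylallyl radical, O2 captures this radical at the carbon γ to the ketone faster than it can rotate, the peroxyl radical is reduced by divalent cobalt and hydrogen transfer to hydroperoxide 16, and 16 closes on the cis-disposed ketone to the six-membered peroxyhemiketal 17 (C3 arises from a planar radical and is racemic); the closest known reaction type is the Co(acac)2/O2 oxidative ring expansion of saturated cyclobutanols to 1,2-dioxan-3-ols and of cyclopropanols to 1,2-dioxolan-3-ols, which has not been shown for cyclobutenols.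

**Step 7**
Reactants: 17 methyl 2-(6-hexadecyl-6-hydroxy-3,6-dihydro-1,2-dioxin-3-yl)acetate
Product: 18 methyl 2-[(3S*,6S*)-6-hexadecyl-6-methoxy-3,6-dihydro-1,2-dioxin-3-yl]acetate (racemate, OMe cis to CH2CO2Me)
Conditions: MeOH, p-toluenesulfonic acid monohydrate (5 mol %), 0 °C → rt; SiO2 separation of the 6-epimers
Reagents that add atoms: methanol, CO
Why: Acid-catalysed peroxyhemiketal-to-peroxyketal exchange through the cyclic peroxy-oxocarbenium ion is established for this ring system and sets C6 relative to C3 under thermodynamic (anomeric) control, so both 6-epimers form (ratio to be determined); the cis isomer (axial OMe, pseudo-equatorial side chain) is isolated and the other epimer is re-equilibrated under the same conditions.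

**Step 8**
Reactants: 18 methyl 2-[(3S*,6S*)-6-hexadecyl-6-methoxy-3,6-dihydro-1,2-dioxin-3-yl]acetate
Product: 19 methyl 2-[(3S,6S)-6-hexadecyl-6-methoxy-3,6-dihydro-1,2-dioxin-3-yl]acetate (6-epi-chondrillin)
Conditions: 9-O-acetylcupreidine (C21H24N2O3, 10 mol %), CH2Cl2, 0 °C, to about 55% conversion; SiO2
Reagents that add atoms: none
Why: Proposed new method: kinetic resolution of a racemic 6-alkoxy-3,6-dihydro-1,2-dioxine by enantiomer-selective Kornblum–DeLaMare fragmentation, in which the quinuclidine nitrogen of the bifunctional cinchona base removes H-3 while its phenolic OH hydrogen-bonds to the peroxide, so the (3R,6R) antipode is deprotonated faster and collapses to a polar Z-enedione and methanol, leaving (3S,6S)-19 with C3 selected here and C6 untouched; the closest known reaction type is the cinchona-base-catalysed enantioselective Kornblum–DeLaMare desymmetrisation of meso-1,2-dioxenes, which has not been shown as a resolution of monocyclic peroxyketals.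

**Compound list**
1 | 1-bromohexane | CCCCCCBr | starting material
2 | 1-bromo-5-chloropentane | ClCCCCCBr | starting material
3 | hexylmagnesium bromide | CCCCCC[Mg]Br | intermediate
4 | 1-chloroundecane | CCCCCCCCCCCCl | intermediate
5 | undecylmagnesium chloride | CCCCCCCCCCC[Mg]Cl | intermediate
6 | 1-chlorohexadecane | CCCCCCCCCCCCCCCCCl | intermediate
7 | cyclobutanone | O=C1CCC1 | starting material
8 | methyl bromoacetate | COC(=O)CBr | starting material
9 | 1-(cyclobut-1-en-1-yl)pyrrolidine | C1CC(=C1)N1CCCC1 | intermediate
10 | 1-[2-(2-methoxy-2-oxoethyl)cyclobutylidene]pyrrolidinium bromide (racemic) | COC(=O)CC1CCC1=[N+]1CCCC1.[Br-] | intermediate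
11 | methyl 2-(2-oxocyclobutyl)acetate (racemic) | COC(=O)CC1CCC1=O | intermediate
12 | methyl 2-[2-(trimethylsilyloxy)cyclobut-2-en-1-yl]acetate (racemic) | COC(=O)CC1CC=C1O[Si](C)(C)C | intermediate
13 | methyl 2-(4-oxocyclobut-2-en-1-yl)acetate (racemic) | COC(=O)CC1C=CC1=O | intermediate
14 | hexadecylmagnesium chloride | CCCCCCCCCCCCCCCC[Mg]Cl | intermediate
15 | methyl 2-[(1S*,4R*)-4-hexadecyl-4-hydroxycyclobut-2-en-1-yl]acetate (racemate; the (1S,4R) enantiomer is drawn to show the cis relative configuration) | COC(=O)C[C@H]1C=C[C@]1(O)CCCCCCCCCCCCCCCC | intermediate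
16 | methyl (4Z)-3-hydroperoxy-6-oxodocos-4-enoate (racemic at C3) | CCCCCCCCCCCCCCCCC(=O)/C=C\C(OO)CC(=O)OC | intermediate
17 | methyl 2-(6-hexadecyl-6-hydroxy-3,6-dihydro-1,2-dioxin-3-yl)acetate (racemic at C3, C6 anomeric mixture) | CCCCCCCCCCCCCCCCC1(O)C=CC(CC(=O)OC)OO1 | intermediate
18 | methyl 2-[(3S*,6S*)-6-hexadecyl-6-methoxy-3,6-dihydro-1,2-dioxin-3-yl]acetate (racemate, both enantiomers written) | CCCCCCCCCCCCCCCC[C@@]1(OC)C=C[C@H](CC(=O)OC)OO1.CCCCCCCCCCCCCCCC[C@]1(OC)C=C[C@@H](CC(=O)OC)OO1 | intermediate
19 | methyl 2-[(3S,6S)-6-hexadecyl-6-methoxy-3,6-dihydro-1,2-dioxin-3-yl]acetate (6-epi-chondrillin) | CCCCCCCCCCCCCCCC[C@@]1(OC)C=C[C@H](CC(=O)OC)OO1 | target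

**Totals**
Total step count: 8. Longest linear sequence: 6 steps (1, 2, 5, 6, 7, 8; equally 3, 4, 5, 6, 7, 8).

**Three steps most likely to fail**

Step 6 (the new ring expansion). The risks are loss of the Z geometry in the acylallyl radical, O2 capture at the carbon α to the ketone, and thermal opening of the cyclobutenol. The fallback uses known chemistry; it sets out from 15 and returns at 17. Heating 15 in toluene at 90 °C opens the cyclobutenol by the usual electrocyclic reaction, and tautomerisation (trace Et3N) gives the conjugated enone methyl (4E)-6-oxodocos-4-enoate F1. Sensitised photooxygenation of F1 (O2, 5,10,15,20-tetraphenylporphyrin, medium-pressure Hg lamp through Pyrex, CH2Cl2, 0 °C) proceeds by photoenolisation to the Z-dienol and capture of singlet oxygen across the diene, which is the established entry to 3,6-dihydro-1,2-dioxin-3-ols, and gives 17.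

Step 4 (dehydrogenation to a sensitive 4-monosubstituted cyclobutenone). The risks are poor turnover of the palladium cycle on a strained enol ether and decomposition of 13 in DMSO. The fallback sets out from 11 and returns at 13. Deprotonation with LiN(i-Pr)2 and trapping with PhSeCl at −78 °C gives methyl 2-[2-oxo-3-(phenylselanyl)cyclobutyl]acetate F2. NaIO4 in aqueous MeOH at 0 °C oxidises it to methyl 2-[2-oxo-3-(phenylseleninyl)cyclobutyl]acetate F3, which undergoes syn-elimination below room temperature to 13.

Step 8 (the new kinetic resolution). The selectivity factor on a monocyclic peroxyketal is unknown, and the base may also erode the wanted enantiomer. The fallback uses known practice; it sets out from 18 and returns at 19: the enantiomers of 18 are separated directly by preparative HPLC on a chiral stationary phase (amylose tris(3,5-dimethylphenylcarbamate), hexane/2-propanol). This makes no new compound (entry F0).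

**Further compounds**
F1 | step 6 | methyl (4E)-6-oxodocos-4-enoate | CCCCCCCCCCCCCCCCC(=O)/C=C/CCC(=O)OC
F2 | step 4 | methyl 2-[2-oxo-3-(phenylselanyl)cyclobutyl]acetate | COC(=O)CC1CC([Se]c2ccccc2)C1=O
F3 | step 4 | methyl 2-[2-oxo-3-(phenylseleninyl)cyclobutyl]acetate | COC(=O)CC1CC([Se](=O)c2ccccc2)C1=O
F0 | step 8 | none | none
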